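# Proposed total synthesis of CNP0172909.1 (single enantiomer)

Atom labels used throughout: dihydrobenzofuran 1 is O1, C2, C3, C3a, C4–C7, C7a (benzo ring B); dihydrobenzofuran 2 carries primed labels (benzo ring C). "Fragment 2 aryl" stands for the (2R,3R)-7-(benzyloxy)-2-[4-(benzyloxy)phenyl]-3-[3,5-bis(benzyloxy)phenyl]-2,3-dihydro-1-benzofuran-5-yl group. PTAD = N-phthaloyl-adamantylglycinate.

Remark on protecting groups: the six phenol oxygens that stay masked to the end are carried as benzyl ethers, not methyl ethers, because a BBr3-type demethylation is not expected to be tolerated by a 4-styryl-2-aryl-2,3-dihydrobenzofuran, whereas benzyl ethers can be removed at −78 °C.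

Remark on catalyst sense: the facial sense of Rh2(R-PTAD)4 (step 7) and of (R)-BINAP (step 10) is assigned by analogy with simpler substrates; the antipodal catalyst would be used if the sense proved opposite.

## Analysis of the target

The molecule is a stilbenoid trimer built from two trans-2,3-diaryl-2,3-dihydrobenzofurans joined through the C3–C5' bond. Ring B carries a hydroxyl at C6 and an (E)-4-hydroxystyryl group at C4; ring C carries a hydroxyl at C7'; C2 and C2' bear 4-hydroxyphenyl groups and C3' a 3,5-dihydroxyphenyl group. There are four stereocentres, C2 (S), C3 (S), C2' (R) and C3' (R), with the two substituents trans in each furan ring. C3 and C3' are benzhydryl-type methines that cannot epimerise easily. C2 and C2' are 4-oxybenzylic ether carbons whose C–O bonds ionise under acid, so their configuration follows thermodynamically (trans) from the neighbouring centre. The sensitive features are the seven free phenols (air oxidation), the electron-rich E-stilbene, and the two benzylic C–O bonds, which open under protic or Lewis acid next to an alkene that can capture the resulting cation. The hard part is C3: a crowded methine that links fragment 2, C2 and a ring B substituted at both ortho positions (styryl at C4, oxygen at C7a), and that must be set in one absolute configuration relative to the remote centres of fragment 2. The strategy rests on ring B (C3a, C4, C5, C6, C7, C7a) being a 5-styrylresorcinol: oxygens at C6 and C7a, styryl at C4 and C3 on C3a is the pattern of an aldol-folded polyketide chain, with C3 standing where the chain's carboxyl carbon would be.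

## Retrosynthetic reasoning

**Target 34 to hexabenzyl ether 33.** Six O–benzyl bonds are cut last. Benzyl ethers are chosen because their cleavage can be run at −78 °C with a cation scavenger, the mildest known unmasking for a polyphenol that contains both a stilbene and acid-labile dihydrobenzofurans. The C6 hydroxyl needs no protection because it is born free in the ring-forming step.

**33 to resorcinol 32 (O1–C2).** The furan ring of dihydrobenzofuran 1 is opened at O1–C2, giving a C7a phenol and a silylated 4-benzyloxybenzylic carbinol at C2. The cut is made there because that carbon ionises readily and only the C7a hydroxyl can reach it. The forward closure is reversible and delivers the trans ring under control by C3, so the configuration of C2 in all earlier intermediates does not matter.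

**32 to triketone 30 (C3a–C4, the key disconnection).** Ring B is opened between C3a and C4 to the open-chain 3,5,7-triketone 30, which carries the cinnamoyl group at one end and C3 with all of fragment 2 at the other. The cut is placed there because it is the only aldol closure the chain allows (the cinnamoyl end has no α-hydrogen), so the oxygenation pattern and the position of the styryl group are unambiguous. What is gained is that C3 never has to be bonded to a preformed, doubly ortho-substituted arene: it is set earlier on a small lactone, and ring B with its stilbene is built around it from cheap acyclic pieces. The forward reaction must favour C-aldol closure and aromatisation over conjugate addition, pyranone formation and chain cleavage, without disturbing C3 or the silyl ether.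

**30 to Weinreb amide 25 and diketone 28 (C7–C7a).** The chain is cut between C7 and C7a into amide 25 and the terminal carbanion of diketone 28 (dianion 29). A Weinreb amide is used so that the adduct stays masked until work-up. Diketone 28 comes from acetylacetone 26 and aldehyde 27 by condensation at a terminal methyl group.

**25 to aldehyde 20 and aryl bromide 21 (C2–aryl).** After removing the silyl group (24), the C2–aryl bond is cut to aldehyde 20 and arylcerium 23, made from 21 via 22. This is the shortest way to bring in the C2 aryl group and oxygen together; the imperfect control at C2 is tolerable for the reason given above. Aldehyde 20 goes back through alcohol 19 to lactone 18 by oxidation and ring opening.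

**18 to boronic acid 16 and butenolide 17 (C3–C5').** The bond joining the two halves is cut by a catalyst-controlled asymmetric conjugate addition. This sets C3 by the catalyst alone, independent of the three remote centres of fragment 2, on an unhindered acceptor, and gives both flanking carbons (future C2 and C3a/C7a) at useful oxidation levels.

**16 to bromide 13, cis isomer 12 and hydrazone 10 (C2'–C3').** Boronic acid 16 comes from bromide 13 via 14 and 15. The furan ring of fragment 2 is cut at C2'–C3', back to diazo compound 11 and hydrazone 10: a catalyst-controlled carbene insertion into the benzylic ether C–H bond sets C3' with its aryl group already in place, and acid then moves C2' to the trans position (12 to 13).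

**10 to simple arenes.** Hydrazone 10 derives from ketone 9, made by oxidation of carbinol 8, itself from aldehyde 5 and Grignard reagent 7 (from bromide 6). Aldehyde 5 comes from phenol 3 and benzylic chloride 4, and 3 from catechol 2 and commercial aldehyde 1 by demethylation and regioselective benzylation.

## Alternatives that were turned down

**Alternative 1:** The disconnection concerns only dihydrobenzofuran 2: the C3'–C3a' bond is traced back to an aryl shift in flavanone A2. In the forward step PhI(OAc)2 with H2SO4 in HC(OMe)3 makes ring C migrate from the carbonyl carbon to the adjacent carbon, the pyranone contracts to the furan ring, and trans ester A1 results. In its favour, flavanone chemistry is cheap and scalable, the key step needs no transition metal, the trans geometry is thermodynamic because C3' is α to the ester, and the chloride is a handle for later borylation. Against it, A1 carries a carboxylate at C3' where the target has a 3,5-dihydroxyphenyl ring. Turning an ester on a stereogenic benzylic carbon into an arene requires a second ring construction or a decarboxylative arylation, both long. The C2 centre of A2 can racemise through the ring-opened chalcone under acid. The plan also leaves C3, ring B and the stilbene unaddressed. On cost and robustness of its key step it is stronger than the carbene insertion of step 7. The chosen route offers instead a C3' that is formed with its aryl group already attached, and it spends its key step on the harder half of the molecule.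

**Alternative 2:** Both O1–C2 and O1'–C2' are cut at once. In the forward step HCl in methanol removes three MOM groups and ionises two benzylic carbinols, and the ring B and ring C phenols capture the cations to give A3. In its favour it is highly convergent, both trans relationships arise under thermodynamic control in one flask, and the logic at C2 is the same as in step 18 here; on this point it is as strong, and more economical. Against it, the precursor must already contain the whole skeleton with C3 and C3' set and with ring B attached to C3 as a doubly ortho-substituted arene, which is exactly the crowded centre that is hardest to make enantioselectively. Two cations are generated next to an electron-rich stilbene, which invites cation–alkene cyclisation. A3 is a hexamethyl ether, so the route ends in a BBr3 demethylation that a 4-styryl-dihydrobenzofuran is unlikely to survive. The chosen route sets C3 by a conjugate addition to butenolide 17, builds ring B afterwards, generates only one cation, and ends with a low-temperature debenzylation.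

**Alternative 3:** Ring B and the furan ring are cut together at C3a–C7a, C4–C5 and C6–C7. In the forward step RhCl(PPh3)3 joins the ynol ether and the enyne alkyne of a 1,6-diyne (tethered through O1–C2–C3) with ethoxyacetylene A5, giving A4. In its favour, three C–C bonds and two rings form in one neutral operation, more than the single bond and ring of the chosen key step, and no cation is needed because C2 and C3 are carried in the tether. Against it, the tether does not dictate the orientation of A5 (ethoxy at C6 or at C5). A secondary benzylic alkynyl ether at C2 is prone to rearrangement and hydrolysis. The alkene of the enyne can enter the metallacycle. The trans C2/C3 relationship would have to be built in an acyclic precursor without thermodynamic help. One ethyl and six methyl ethers must be cleaved at the end. In the chosen route the regiochemistry is written into the carbonyl positions of triketone 30, C2 is corrected thermodynamically, and the C6 hydroxyl emerges free.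

Key step: step 17

## Route

Step 1
Reactants: 1 5-bromo-2-hydroxy-3-methoxybenzaldehyde
Product: 2 5-bromo-2,3-dihydroxybenzaldehyde
Conditions: BBr3 (2.5 equiv), CH2Cl2, −78 °C to rt; then H2O
Reagents that add atoms: none
Why: Lewis-acid cleavage of the aryl methyl ether (BBr3 demethylation), assisted by chelation to the neighbouring phenoxide; the formyl group and the aryl bromide are inert and no benzyl ether is present yet.

Step 2
Reactants: 2 5-bromo-2,3-dihydroxybenzaldehyde
Product: 3 3-(benzyloxy)-5-bromo-2-hydroxybenzaldehyde
Conditions: NaH (2.2 equiv), DMSO/THF, 0 °C to rt; BnBr (1.0 equiv), rt; aq. NH4Cl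
Reagents that add atoms: benzyl bromide BrCc1ccccc1
Why: Williamson etherification of the catecholate dianion: the 2-phenoxide is conjugated with and chelated to the formyl group, so one equivalent of halide should alkylate the more nucleophilic 3-phenoxide, which becomes the C7' oxygen.

Step 3
Reactants: 3 3-(benzyloxy)-5-bromo-2-hydroxybenzaldehyde; 4 1-(benzyloxy)-4-(chloromethyl)benzene
Product: 5 3-(benzyloxy)-2-{[4-(benzyloxy)phenyl]methoxy}-5-bromobenzaldehyde
Conditions: K2CO3 (2 equiv), KI (cat.), DMF, 60 °C
Reagents that add atoms: none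
Why: Williamson etherification of the remaining hindered ortho-phenol; the benzylic CH2 introduced here is the future C2' and already carries its aryl group.

Step 4
Reactants: 5 3-(benzyloxy)-2-{[4-(benzyloxy)phenyl]methoxy}-5-bromobenzaldehyde; 6 1,3-bis(benzyloxy)-5-bromobenzene
Product: 8 [3-(benzyloxy)-2-{[4-(benzyloxy)phenyl]methoxy}-5-bromophenyl][3,5-bis(benzyloxy)phenyl]methanol (racemic), via [3,5-bis(benzyloxy)phenyl]magnesium bromide 7 (not isolated)
Conditions: 6, Mg, I2 (cat.), THF, reflux; then 5, THF, 0 °C; aq. NH4Cl
Reagents that add atoms: none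
Why: Grignard addition to the aldehyde; an aryl Grignard reagent does not exchange with the aryl bromide of 5 at 0 °C, and the new carbinol centre (racemic) is erased in step 5.

Step 5
Reactants: 8 the diaryl carbinol of step 4
Product: 9 [3-(benzyloxy)-2-{[4-(benzyloxy)phenyl]methoxy}-5-bromophenyl][3,5-bis(benzyloxy)phenyl]methanone
Conditions: Dess–Martin periodinane (1.3 equiv), NaHCO3, CH2Cl2, rt
Reagents that add atoms: none
Why: Dess–Martin oxidation of the diaryl carbinol to the benzophenone under buffered conditions that leave the benzylic ethers untouched.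

Step 6
Reactants: 9 the benzophenone of step 5
Product: 10 hydrazone of ketone 9 (E/Z mixture)
Conditions: N2H4·H2O (10 equiv), AcOH (cat.), n-BuOH, 110 °C
Reagents that add atoms: hydrazine hydrate NN.O
Why: Hydrazone condensation; the ortho-disubstituted benzophenone needs excess hydrazine and heat, and the C=N geometry is irrelevant because it is lost in step 7.

Step 7
Reactants: 10 hydrazone of ketone 9
Product: 12 (2S,3R)-7-(benzyloxy)-2-[4-(benzyloxy)phenyl]-3-[3,5-bis(benzyloxy)phenyl]-5-bromo-2,3-dihydro-1-benzofuran (cis), via diaryldiazomethane 11 (not isolated)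
Conditions: MnO2 (8 equiv), CH2Cl2, 0 °C; then Rh2(R-PTAD)4 (1 mol%), 0 °C to rt
Reagents that add atoms: none
Why: MnO2 dehydrogenates the hydrazone to diaryldiazomethane 11, and Rh2(R-PTAD)4 converts it into a donor/donor carbene that inserts into the O–CH2 bond five atoms away (intramolecular 1,5-C–H insertion), forming C2'–C3' and the furan ring. The chiral catalyst should fix C3' as (R), and the concerted insertion gives the cis-2,3-diaryl isomer kinetically, so C2' is (S) here and is corrected in step 8.

Step 8
Reactants: 12 the cis-dihydrobenzofuran of step 7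
Product: 13 (2R,3R)-7-(benzyloxy)-2-[4-(benzyloxy)phenyl]-3-[3,5-bis(benzyloxy)phenyl]-5-bromo-2,3-dihydro-1-benzofuran (trans)
Conditions: CF3CO2H (5 equiv), CH2Cl2, 0 °C to rt
Reagents that add atoms: none
Why: Acid reversibly ionises the C2'–O1' bond to the 4-benzyloxybenzylic cation and the phenol recloses to the thermodynamically preferred trans isomer (epimerisation at C2' only, to (R)); C3' has no pathway for inversion and no ring carbon can reach the cation to form a carbocycle.

Step 9
Reactants: 13 the trans bromide of step 8
Product: 16 (fragment 2 aryl)boronic acid, via (fragment 2 aryl)lithium 14 (not isolated), via lithium triisopropoxy(fragment 2 aryl)borate 15 (not isolated)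
Conditions: n-BuLi (1.1 equiv), THF, −78 °C; B(OiPr)3 (1.5 equiv), −78 to 0 °C; 1 M HCl
Reagents that add atoms: triisopropyl borate CC(C)OB(OC(C)C)OC(C)C; water O
Why: Bromine–lithium exchange at −78 °C is faster than deprotonation of any benzylic position, and trapping with the borate ester followed by hydrolysis gives the boronic acid.

Step 10
Reactants: 16 (fragment 2 aryl)boronic acid; 17 2(5H)-furanone
Product: 18 (4R)-4-(fragment 2 aryl)oxolan-2-one
Conditions: [Rh(OH)((R)-BINAP)]2 (3 mol% Rh), 17 (3 equiv), dioxane/H2O 10:1, 50 °C
Reagents that add atoms: none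
Why: Hayashi–Miyaura asymmetric 1,4-addition: the aryl group passes from boron to rhodium and inserts into the butenolide C=C on the face selected by (R)-BINAP, and water protonates the rhodium enolate. This creates C3 (as (4R) in the lactone) under catalyst control, independent of the remote centres of fragment 2; the cheap butenolide is used in excess so that the boronic acid is the limiting partner.

Step 11
Reactants: 18 (4R)-4-(fragment 2 aryl)oxolan-2-one
Product: 19 (3R)-3-(fragment 2 aryl)-4-hydroxy-N-methoxy-N-methylbutanamide
Conditions: MeNH(OMe)·HCl (3 equiv), AlMe3 (3 equiv), CH2Cl2, 0 °C to rt; aq. KNaC4H4O6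
Reagents that add atoms: N,O-dimethylhydroxylamine hydrochloride CNOC.Cl
Why: Aminolysis of the γ-lactone by the aluminium amide Me(Cl)Al–N(OMe)Me made in the flask (Weinreb amidation); benzyl ethers and C3 are unaffected, and the product is used promptly because it can relactonise.

Step 12
Reactants: 19 the hydroxy Weinreb amide of step 11
Product: 20 (3R)-3-(fragment 2 aryl)-N-methoxy-N-methyl-4-oxobutanamide
Conditions: Dess–Martin periodinane (1.3 equiv), NaHCO3 (5 equiv), CH2Cl2, 0 °C; used crude at once
Reagents that add atoms: none
Why: Dess–Martin oxidation of the primary alcohol under buffered, base-free conditions, chosen to keep enolisation of the α-aryl aldehyde (and hence epimerisation at C3) to a minimum.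

Step 13
Reactants: 20 the aldehyde of step 12; 21 1-(benzyloxy)-4-bromobenzene
Product: 24 (3R,4S)-4-[4-(benzyloxy)phenyl]-3-(fragment 2 aryl)-4-hydroxy-N-methoxy-N-methylbutanamide, via 4-(benzyloxy)phenyllithium 22 (not isolated), via [4-(benzyloxy)phenyl]cerium dichloride 23 (not isolated)
Conditions: 21 (1.6 equiv), n-BuLi, THF, −78 °C; CeCl3 (anhydrous, 1.7 equiv), −78 °C; then 20, −78 °C; AcOH/THF quench at −78 °C
Reagents that add atoms: none
Why: Arylcerium 23 is weakly basic and strongly carbonyl-selective, so it should add to the aldehyde at −78 °C without enolising it or touching the Weinreb amide. Felkin–Anh addition (fragment 2 aryl anti to the incoming aryl group) should favour the (4S) carbinol; the ratio is not critical because C2 is ionised and re-set in step 18.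

Step 14
Reactants: 24 the carbinol of step 13
Product: 25 (3R,4S)-4-[4-(benzyloxy)phenyl]-3-(fragment 2 aryl)-4-[(tert-butyldimethylsilyl)oxy]-N-methoxy-N-methylbutanamide
Conditions: TBSOTf (1.5 equiv), 2,6-lutidine (3 equiv), CH2Cl2, −40 to 0 °C
Reagents that add atoms: tert-butyldimethylsilyl trifluoromethanesulfonate CC(C)(C)[Si](C)(C)OS(=O)(=O)C(F)(F)F
Why: Silylation of the secondary benzylic alcohol with the silyl triflate; the silyl ether stops relactonisation onto the Weinreb amide and later keeps the C2 oxygen from forming a cyclic ketal with the C7a carbonyl.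

Step 15
Reactants: 26 acetylacetone; 27 4-(benzyloxy)benzaldehyde
Product: 28 (E)-6-[4-(benzyloxy)phenyl]hex-5-ene-2,4-dione
Conditions: 26 (3 equiv), B2O3 (1.5 equiv), EtOAc, 80 °C; then 27, B(OnBu)3 (1 equiv), n-BuNH2 (0.2 equiv), 80 °C; then 1 M HCl, 60 °C
Reagents that add atoms: none
Why: Boron-templated aldol condensation (Pabon-type): chelation of the diketone to boron blocks the central carbon, so the aldehyde condenses at a terminal methyl group and dehydrates to the E-enone; excess diketone suppresses double condensation.

Step 16
Reactants: 25 the silylated Weinreb amide of step 14; 28 (E)-6-[4-(benzyloxy)phenyl]hex-5-ene-2,4-dione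
Product: 30 (1E,9R,10S)-1,10-bis[4-(benzyloxy)phenyl]-10-[(tert-butyldimethylsilyl)oxy]-9-(fragment 2 aryl)dec-1-ene-3,5,7-trione, via dilithium dienolate 29 (not isolated)
Conditions: 28 (2 equiv), LDA (4.2 equiv), THF, −78 to 0 °C; then 25, −78 to −20 °C; AcOH quench
Reagents that add atoms: none
Why: Claisen-type chain extension of a β-diketone dianion (Harris acylation): the terminal carbanion of 29 adds to the Weinreb amide and forms C7–C7a, and the chelated tetrahedral adduct survives until the acidic quench, so neither over-addition nor quenching of the dianion by the acidic triketone can occur. The cinnamoyl end has no α-hydrogen, so the dianion forms only at the methyl end; C3 is β to the amide carbonyl and is not affected.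

Step 17
Reactants: 30 the triketone of step 16
Product: 32 5-{(E)-2-[4-(benzyloxy)phenyl]ethenyl}-4-{(1S,2S)-2-[4-(benzyloxy)phenyl]-2-[(tert-butyldimethylsilyl)oxy]-1-(fragment 2 aryl)ethyl}benzene-1,3-diol, via cyclic aldol adduct 31 (not isolated)
Conditions: KOH (1 M in MeOH, 5 equiv), THF/MeOH 1:1, degassed, Ar, rt to 40 °C; AcOH to pH 5
Reagents that add atoms: none
Why: Base converts 30 into its enolates; the doubly activated C5 and C7 positions are deprotonated first but have no six-membered closure open to them, whereas the C3a enolate (C3a=C7a–O−), present in small equilibrium amount, attacks the cinnamoyl carbonyl C4 and forms C3a–C4. This closes ring B as aldol 31 in a 6-(enolendo)-exo-trig mode; loss of the C4 hydroxyl by β-elimination and enolisation of the C6 and C7a carbonyls then give resorcinol 32. The closest known reaction is the base-mediated aldol cyclisation of open-chain 1,3,5-triketones to resorcinols (heptane-2,4,6-trione to orcinol), the folding used by stilbene synthases. Only one such closure is possible because the cinnamoyl end has no α-hydrogen, so the regiochemistry (oxygen at C6 and C7a, styryl at C4, C3 on C3a) is fixed by the positions of the carbonyl groups. No stereocentre is created in 32, the two sp3 ring centres of 31 being lost on aromatisation; C3 is β to the C7a carbonyl, carries no leaving group and cannot enolise, so the configuration from step 10 is retained. The selectivity required is C-aldol over conjugate addition (of C7 or of an enol oxygen) to the styryl ketone, over 4-pyranone formation and over retro-Claisen cleavage: the conjugate additions are reversible in base and drain through the irreversible aromatisation, pyranone formation needs acid, and cleavage is limited by moderate temperature and a modest excess of base. The silyl ether keeps the C2 oxygen from adding to the C7a carbonyl and, like the benzyl ethers, is stable to KOH in methanol; oxygen is excluded because the resorcinolate is air-sensitive.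

Step 18
Reactants: 32 the resorcinol of step 17
Product: 33 (2S,3S)-2-[4-(benzyloxy)phenyl]-4-{(E)-2-[4-(benzyloxy)phenyl]ethenyl}-3-(fragment 2 aryl)-2,3-dihydro-1-benzofuran-6-ol
Conditions: TsOH·H2O (0.5 equiv), CH2Cl2, 0 °C to rt, short contact time
Reagents that add atoms: none
Why: Acid ionises the C2–O bond of the 4-benzyloxybenzylic silyl ether; of the two ring B phenols only the C7a hydroxyl can reach the cation, and its capture forms O1–C2 and the five-membered ring. Closure and any reopening are reversible, so the C2 aryl group settles anti to the C3 substituent (trans, (2S)) under thermodynamic control by C3, and both C2 epimers of the precursor converge; catalytic acid, low temperature and short contact are meant to keep the stilbene out of the cation chemistry.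

Step 19
Reactants: 33 the hexabenzyl ether of step 18
Product: 34 (2S,3S)-3-[(2R,3R)-3-(3,5-dihydroxyphenyl)-7-hydroxy-2-(4-hydroxyphenyl)-2,3-dihydro-1-benzofuran-5-yl]-2-(4-hydroxyphenyl)-4-[(E)-2-(4-hydroxyphenyl)ethenyl]-2,3-dihydro-1-benzofuran-6-ol (CNP0172909.1)
Conditions: BCl3 (1 M in CH2Cl2, 14 equiv), pentamethylbenzene (21 equiv), CH2Cl2, −78 °C; MeOH/CHCl3 quench at −78 °C
Reagents that add atoms: none
Why: BCl3-mediated cleavage of aryl benzyl ethers at −78 °C with pentamethylbenzene as a non-coordinating scavenger that removes the benzyl cations by Friedel–Crafts alkylation; the low temperature and the scavenger are intended to spare the stilbene and the two benzylic C–O bonds of the dihydrobenzofurans, and no stereocentre is touched.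

## Compound list

1 | 5-bromo-2-hydroxy-3-methoxybenzaldehyde | COc1cc(Br)cc(C=O)c1O | starting material
2 | 5-bromo-2,3-dihydroxybenzaldehyde | Oc1cc(Br)cc(C=O)c1O | intermediate
3 | 3-(benzyloxy)-5-bromo-2-hydroxybenzaldehyde | O=Cc1cc(Br)cc(OCc2ccccc2)c1O | intermediate
4 | 1-(benzyloxy)-4-(chloromethyl)benzene | ClCc1ccc(OCc2ccccc2)cc1 | starting material
5 | 3-(benzyloxy)-2-{[4-(benzyloxy)phenyl]methoxy}-5-bromobenzaldehyde | O=Cc1cc(Br)cc(OCc2ccccc2)c1OCc1ccc(OCc2ccccc2)cc1 | intermediate
6 | 1,3-bis(benzyloxy)-5-bromobenzene | Brc1cc(OCc2ccccc2)cc(OCc2ccccc2)c1 | starting material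
7 | [3,5-bis(benzyloxy)phenyl]magnesium bromide | Br[Mg]c1cc(OCc2ccccc2)cc(OCc2ccccc2)c1 | intermediate (not isolated)
8 | [3-(benzyloxy)-2-{[4-(benzyloxy)phenyl]methoxy}-5-bromophenyl][3,5-bis(benzyloxy)phenyl]methanol, racemic | OC(c1cc(OCc2ccccc2)cc(OCc2ccccc2)c1)c1cc(Br)cc(OCc2ccccc2)c1OCc1ccc(OCc2ccccc2)cc1 | intermediate
9 | [3-(benzyloxy)-2-{[4-(benzyloxy)phenyl]methoxy}-5-bromophenyl][3,5-bis(benzyloxy)phenyl]methanone | O=C(c1cc(OCc2ccccc2)cc(OCc2ccccc2)c1)c1cc(Br)cc(OCc2ccccc2)c1OCc1ccc(OCc2ccccc2)cc1 | intermediate
10 | hydrazone of ketone 9 (E/Z mixture) | NN=C(c1cc(OCc2ccccc2)cc(OCc2ccccc2)c1)c1cc(Br)cc(OCc2ccccc2)c1OCc1ccc(OCc2ccccc2)cc1 | intermediate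
11 | diaryldiazomethane from 10 | [N-]=[N+]=C(c1cc(OCc2ccccc2)cc(OCc2ccccc2)c1)c1cc(Br)cc(OCc2ccccc2)c1OCc1ccc(OCc2ccccc2)cc1 | intermediate (not isolated)
12 | (2S,3R)-7-(benzyloxy)-2-[4-(benzyloxy)phenyl]-3-[3,5-bis(benzyloxy)phenyl]-5-bromo-2,3-dihydro-1-benzofuran (cis) | Brc1cc(OCc2ccccc2)c2c(c1)[C@@H](c1cc(OCc3ccccc3)cc(OCc3ccccc3)c1)[C@@H](c1ccc(OCc3ccccc3)cc1)O2 | intermediate
13 | (2R,3R)-7-(benzyloxy)-2-[4-(benzyloxy)phenyl]-3-[3,5-bis(benzyloxy)phenyl]-5-bromo-2,3-dihydro-1-benzofuran (trans) | Brc1cc(OCc2ccccc2)c2c(c1)[C@@H](c1cc(OCc3ccccc3)cc(OCc3ccccc3)c1)[C@H](c1ccc(OCc3ccccc3)cc1)O2 | intermediate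
14 | (fragment 2 aryl)lithium | [Li]c1cc(OCc2ccccc2)c2c(c1)[C@@H](c1cc(OCc3ccccc3)cc(OCc3ccccc3)c1)[C@H](c1ccc(OCc3ccccc3)cc1)O2 | intermediate (not isolated)
15 | lithium triisopropoxy(fragment 2 aryl)borate | [Li+].CC(C)O[B-](OC(C)C)(OC(C)C)c1cc(OCc2ccccc2)c2c(c1)[C@@H](c1cc(OCc3ccccc3)cc(OCc3ccccc3)c1)[C@H](c1ccc(OCc3ccccc3)cc1)O2 | intermediate (not isolated)
16 | (fragment 2 aryl)boronic acid | OB(O)c1cc(OCc2ccccc2)c2c(c1)[C@@H](c1cc(OCc3ccccc3)cc(OCc3ccccc3)c1)[C@H](c1ccc(OCc3ccccc3)cc1)O2 | intermediate
17 | 2(5H)-furanone | O=C1OCC=C1 | starting material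
18 | (4R)-4-(fragment 2 aryl)oxolan-2-one | O=C1C[C@H](c2cc(OCc3ccccc3)c3c(c2)[C@@H](c2cc(OCc4ccccc4)cc(OCc4ccccc4)c2)[C@H](c2ccc(OCc4ccccc4)cc2)O3)CO1 | intermediate
19 | (3R)-3-(fragment 2 aryl)-4-hydroxy-N-methoxy-N-methylbutanamide | CON(C)C(=O)C[C@H](c1cc(OCc2ccccc2)c2c(c1)[C@@H](c1cc(OCc3ccccc3)cc(OCc3ccccc3)c1)[C@H](c1ccc(OCc3ccccc3)cc1)O2)CO | intermediate
20 | (3R)-3-(fragment 2 aryl)-N-methoxy-N-methyl-4-oxobutanamide | CON(C)C(=O)C[C@H](c1cc(OCc2ccccc2)c2c(c1)[C@@H](c1cc(OCc3ccccc3)cc(OCc3ccccc3)c1)[C@H](c1ccc(OCc3ccccc3)cc1)O2)C=O | intermediate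
21 | 1-(benzyloxy)-4-bromobenzene | Brc1ccc(OCc2ccccc2)cc1 | starting material
22 | 4-(benzyloxy)phenyllithium | [Li]c1ccc(OCc2ccccc2)cc1 | intermediate (not isolated)
23 | [4-(benzyloxy)phenyl]cerium dichloride | Cl[Ce](Cl)c1ccc(OCc2ccccc2)cc1 | intermediate (not isolated)
24 | (3R,4S)-4-[4-(benzyloxy)phenyl]-3-(fragment 2 aryl)-4-hydroxy-N-methoxy-N-methylbutanamide | CON(C)C(=O)C[C@H](c1cc(OCc2ccccc2)c2c(c1)[C@@H](c1cc(OCc3ccccc3)cc(OCc3ccccc3)c1)[C@H](c1ccc(OCc3ccccc3)cc1)O2)[C@@H](c1ccc(OCc2ccccc2)cc1)O | intermediate
25 | (3R,4S)-4-[4-(benzyloxy)phenyl]-3-(fragment 2 aryl)-4-[(tert-butyldimethylsilyl)oxy]-N-methoxy-N-methylbutanamide | CON(C)C(=O)C[C@H](c1cc(OCc2ccccc2)c2c(c1)[C@@H](c1cc(OCc3ccccc3)cc(OCc3ccccc3)c1)[C@H](c1ccc(OCc3ccccc3)cc1)O2)[C@@H](c1ccc(OCc2ccccc2)cc1)O[Si](C)(C)C(C)(C)C | intermediate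
26 | acetylacetone | CC(=O)CC(=O)C | starting material
27 | 4-(benzyloxy)benzaldehyde | O=Cc1ccc(OCc2ccccc2)cc1 | starting material
28 | (E)-6-[4-(benzyloxy)phenyl]hex-5-ene-2,4-dione | CC(=O)CC(=O)/C=C/c1ccc(OCc2ccccc2)cc1 | intermediate
29 | dilithium dienolate (1,3-dianion) of 28 | [Li+].[Li+].C=C([O-])C=C([O-])/C=C/c1ccc(OCc2ccccc2)cc1 | intermediate (not isolated)
30 | (1E,9R,10S)-1,10-bis[4-(benzyloxy)phenyl]-10-[(tert-butyldimethylsilyl)oxy]-9-(fragment 2 aryl)dec-1-ene-3,5,7-trione | c1ccccc1COc1ccc(/C=C/C(=O)CC(=O)CC(=O)C[C@H](c2cc(OCc3ccccc3)c3c(c2)[C@@H](c2cc(OCc4ccccc4)cc(OCc4ccccc4)c2)[C@H](c2ccc(OCc4ccccc4)cc2)O3)[C@@H](c2ccc(OCc3ccccc3)cc2)O[Si](C)(C)C(C)(C)C)cc1 | intermediate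
31 | 5-{(E)-2-[4-(benzyloxy)phenyl]ethenyl}-4-{(1R,2S)-2-[4-(benzyloxy)phenyl]-2-[(tert-butyldimethylsilyl)oxy]-1-(fragment 2 aryl)ethyl}-5-hydroxycyclohexane-1,3-dione (mixture at the two new ring centres) | c1ccccc1COc1ccc(/C=C/C2(O)CC(=O)CC(=O)C2[C@H](c2cc(OCc3ccccc3)c3c(c2)[C@@H](c2cc(OCc4ccccc4)cc(OCc4ccccc4)c2)[C@H](c2ccc(OCc4ccccc4)cc2)O3)[C@@H](c2ccc(OCc3ccccc3)cc2)O[Si](C)(C)C(C)(C)C)cc1 | intermediate (not isolated)
32 | 5-{(E)-2-[4-(benzyloxy)phenyl]ethenyl}-4-{(1S,2S)-2-[4-(benzyloxy)phenyl]-2-[(tert-butyldimethylsilyl)oxy]-1-(fragment 2 aryl)ethyl}benzene-1,3-diol | c1ccccc1COc1ccc(/C=C/c2cc(O)cc(O)c2[C@H](c2cc(OCc3ccccc3)c3c(c2)[C@@H](c2cc(OCc4ccccc4)cc(OCc4ccccc4)c2)[C@H](c2ccc(OCc4ccccc4)cc2)O3)[C@@H](c2ccc(OCc3ccccc3)cc2)O[Si](C)(C)C(C)(C)C)cc1 | intermediate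
33 | (2S,3S)-2-[4-(benzyloxy)phenyl]-4-{(E)-2-[4-(benzyloxy)phenyl]ethenyl}-3-(fragment 2 aryl)-2,3-dihydro-1-benzofuran-6-ol | c1ccccc1COc1ccc(/C=C/c2cc(O)cc3c2[C@H](c2cc(OCc4ccccc4)c4c(c2)[C@@H](c2cc(OCc5ccccc5)cc(OCc5ccccc5)c2)[C@H](c2ccc(OCc5ccccc5)cc2)O4)[C@@H](c2ccc(OCc4ccccc4)cc2)O3)cc1 | intermediate
34 | CNP0172909.1 | Oc1ccc(/C=C/c2cc(O)cc3c2[C@H](c2cc(O)c4c(c2)[C@@H](c2cc(O)cc(O)c2)[C@H](c2ccc(O)cc2)O4)[C@@H](c2ccc(O)cc2)O3)cc1 | target

## Step count and risk

Total: 19 steps. Longest linear sequence: 18 steps (steps 1–14 and 16–19, from 1 to 34); step 15 is a one-step side branch.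

**Step 17 (key step).** The C3a enolate forms only in small equilibrium amount beside the far more acidic C5 and C7 positions and is shielded by the substituents on C3. Ring closure may therefore be too slow, so that cleavage of the triketone by methoxide, reversible conjugate additions to the styryl ketone, or oxidation consume the material. The fallback gives up building ring B and brings it in intact; it sets out from bromide 13 and comes back at target 34. Resveratrol would be perbenzylated (BnBr, K2CO3) to tri-O-benzylresveratrol F1 and formylated ortho to the styryl group (POCl3, DMF) to 2,4-bis(benzyloxy)-6-{(E)-2-[4-(benzyloxy)phenyl]ethenyl}benzaldehyde F2. The benzyl ether ortho to the formyl group would be removed by chelation (MgBr2·OEt2) to give 4-(benzyloxy)-2-hydroxy-6-{(E)-2-[4-(benzyloxy)phenyl]ethenyl}benzaldehyde F3. Its sodium phenoxide would be treated with aryllithium 14, made from 13 as in step 9, to give o-hydroxybenzhydrol F4. With Cs2CO3 and [4-(benzyloxy)benzyl]dimethylsulfonium chloride F5 (from chloride 4 and dimethyl sulfide), F4 should pass through its o-quinone methide and undergo [4+1] annulation with the sulfur ylide to the trans-dihydrobenzofuran, heptabenzyl ether F6. F6 would form together with its (2R,3R) diastereomer and be separated from it by chromatography; debenzylation as in step 19 returns to 34. The price is the loss of catalyst control at C3.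

**Step 12 (with step 13).** Aldehyde 20 is an α-aryl aldehyde: epimerisation at C3 through its enol during oxidation, work-up or the addition is the main danger, and alcohol 19 may relactonise before it is oxidised. The fallback carries C2 through the acid and ketone oxidation levels instead; it sets out from 19 and comes back at 24. Alcohol 19 would be oxidised directly (TEMPO, PhI(OAc)2, MeCN/H2O) to carboxylic acid F7 and converted (EtSH, EDC·HCl, HOBt) into S-ethyl thioester F8. F8 would be coupled with 4-(benzyloxy)phenylboronic acid under neutral Liebeskind–Srogl conditions (Pd2(dba)3, tri(2-furyl)phosphine, Cu(O2CC4H3S)) to aryl ketone F9. F9 would be reduced with BH3·SMe2 and the Me-CBS oxazaborolidine, the enantiomer being chosen to give the (4S) carbinol 24.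

**Step 16.** The amide carbonyl of 25 is β-branched and flanked by large groups, so addition of the bulky dianion may be slow, leaving room for base-induced loss of the N-methoxy group or recovery of starting materials. The fallback reverses the polarity so that the hindered partner becomes the nucleophile and the electrophile is a non-enolisable cinnamate; it sets out from 25 and comes back at 30. Amide 25 would be acylated onto the small lithium enolate of acetone (excess, THF, −78 °C) to give β-diketone F10. The dianion of F10 (LDA, deprotonation at the unhindered methyl end) would then be acylated with methyl (E)-4-(benzyloxy)cinnamate to give triketone 30.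

**Step 18.** The C2 cation sits next to the C4 styryl group, so capture by the alkene (carbocycle formation) or acid-induced reopening and Friedel–Crafts reactions could compete with capture by the C7a hydroxyl, and the stilbene geometry could be lost. The fallback closes the furan ring before ring B exists, so that the C2–O bond is never ionised; it sets out from 30 and comes back at 33. Triketone 30 would be desilylated (HF·pyridine, THF); the freed C2 hydroxyl should add to the C7a carbonyl and dehydrate to 2-alkylidenetetrahydrofuran F11, a cyclic vinylogous ester. Base (KOH in MeOH, or DBU) would then effect the same C3a-to-C4 aldol condensation and aromatisation, giving 33 directly with retention at C2. This variant needs the (4S) carbinol of step 13 diastereomerically pure, because C2 is no longer corrected.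

**Step 19.** Six benzyl ethers must be cleaved in a product with two Lewis-acid-labile benzylic C–O bonds and a stilbene: ring opening with capture of the cation by the scavenger or the alkene, C-benzylation of the electron-rich rings, and oxidative loss of the free heptaphenol on isolation are all possible. The fallback replaces Lewis-acid cleavage by nucleophilic dealkylation under basic conditions; it sets out from 33 and comes back at 34 without a new isolated compound. NaSEt in degassed DMF at 80–100 °C should attack each benzylic CH2 by SN2, releasing the phenoxides and benzyl ethyl sulfide, followed by acidification under argon.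

## Further compounds

F1 | step 17 | tri-O-benzylresveratrol, (E)-1,3-bis(benzyloxy)-5-{2-[4-(benzyloxy)phenyl]ethenyl}benzene | c1ccccc1COc1ccc(/C=C/c2cc(OCc3ccccc3)cc(OCc3ccccc3)c2)cc1
F2 | step 17 | 2,4-bis(benzyloxy)-6-{(E)-2-[4-(benzyloxy)phenyl]ethenyl}benzaldehyde | O=Cc1c(OCc2ccccc2)cc(OCc2ccccc2)cc1/C=C/c1ccc(OCc2ccccc2)cc1
F3 | step 17 | 4-(benzyloxy)-2-hydroxy-6-{(E)-2-[4-(benzyloxy)phenyl]ethenyl}benzaldehyde | O=Cc1c(O)cc(OCc2ccccc2)cc1/C=C/c1ccc(OCc2ccccc2)cc1
F4 | step 17 | o-hydroxybenzhydrol: [4-(benzyloxy)-2-hydroxy-6-{(E)-2-[4-(benzyloxy)phenyl]ethenyl}phenyl](fragment 2 aryl)methanol, mixture at the carbinol centre | OC(c1c(O)cc(OCc2ccccc2)cc1/C=C/c1ccc(OCc2ccccc2)cc1)c1cc(OCc2ccccc2)c2c(c1)[C@@H](c1cc(OCc3ccccc3)cc(OCc3ccccc3)c1)[C@H](c1ccc(OCc3ccccc3)cc1)O2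
F5 | step 17 | [4-(benzyloxy)benzyl]dimethylsulfonium chloride | C[S+](C)Cc1ccc(OCc2ccccc2)cc1.[Cl-]
F6 | step 17 | heptabenzyl ether of the target, (2S,3S)-6-(benzyloxy)-2-[4-(benzyloxy)phenyl]-4-{(E)-2-[4-(benzyloxy)phenyl]ethenyl}-3-(fragment 2 aryl)-2,3-dihydro-1-benzofuran | c1ccccc1COc1ccc(/C=C/c2cc(OCc6ccccc6)cc3c2[C@H](c2cc(OCc4ccccc4)c4c(c2)[C@@H](c2cc(OCc5ccccc5)cc(OCc5ccccc5)c2)[C@H](c2ccc(OCc5ccccc5)cc2)O4)[C@@H](c2ccc(OCc4ccccc4)cc2)O3)cc1
F7 | step 12 | (2R)-2-(fragment 2 aryl)-4-[methoxy(methyl)amino]-4-oxobutanoic acid | CON(C)C(=O)C[C@H](c1cc(OCc2ccccc2)c2c(c1)[C@@H](c1cc(OCc3ccccc3)cc(OCc3ccccc3)c1)[C@H](c1ccc(OCc3ccccc3)cc1)O2)C(=O)O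
F8 | step 12 | S-ethyl (2R)-2-(fragment 2 aryl)-4-[methoxy(methyl)amino]-4-oxobutanethioate | CON(C)C(=O)C[C@H](c1cc(OCc2ccccc2)c2c(c1)[C@@H](c1cc(OCc3ccccc3)cc(OCc3ccccc3)c1)[C@H](c1ccc(OCc3ccccc3)cc1)O2)C(=O)SCC
F9 | step 12 | (3R)-4-[4-(benzyloxy)phenyl]-3-(fragment 2 aryl)-N-methoxy-N-methyl-4-oxobutanamide | CON(C)C(=O)C[C@H](c1cc(OCc2ccccc2)c2c(c1)[C@@H](c1cc(OCc3ccccc3)cc(OCc3ccccc3)c1)[C@H](c1ccc(OCc3ccccc3)cc1)O2)C(=O)c1ccc(OCc2ccccc2)cc1
F10 | step 16 | (6R,7S)-7-[4-(benzyloxy)phenyl]-6-(fragment 2 aryl)-7-[(tert-butyldimethylsilyl)oxy]heptane-2,4-dione | CC(=O)CC(=O)C[C@H](c1cc(OCc2ccccc2)c2c(c1)[C@@H](c1cc(OCc3ccccc3)cc(OCc3ccccc3)c1)[C@H](c1ccc(OCc3ccccc3)cc1)O2)[C@@H](c1ccc(OCc2ccccc2)cc1)O[Si](C)(C)C(C)(C)C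
F11 | step 18 | (E)-1-[4-(benzyloxy)phenyl]-6-[(4R,5S)-5-[4-(benzyloxy)phenyl]-4-(fragment 2 aryl)oxolan-2-ylidene]hex-1-ene-3,5-dione, exocyclic enol ether geometry not fixed | O=C(/C=C/c1ccc(OCc2ccccc2)cc1)CC(=O)C=C1C[C@H](c2cc(OCc3ccccc3)c3c(c2)[C@@H](c2cc(OCc4ccccc4)cc(OCc4ccccc4)c2)[C@H](c2ccc(OCc4ccccc4)cc2)O3)[C@@H](c2ccc(OCc3ccccc3)cc2)O1
F0 | step 19 | none | none
A1 | alternative 1 | methyl (2R,3R)-trans-5-chloro-7-methoxy-2-(4-methoxyphenyl)-2,3-dihydro-1-benzofuran-3-carboxylate | Clc1cc(OC)c2c(c1)[C@@H](C(=O)OC)[C@H](c1ccc(OC)cc1)O2
A2 | alternative 1 | (2R)-6-chloro-8-methoxy-2-(4-methoxyphenyl)-2,3-dihydro-4H-chromen-4-one | O=C1C[C@H](c2ccc(OC)cc2)Oc2c(OC)cc(Cl)cc21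
A3 | alternative 2 | hexa-O-methyl ether of the target with the C6 hydroxyl free | COc1ccc(/C=C/c2cc(O)cc3c2[C@H](c2cc(OC)c4c(c2)[C@@H](c2cc(OC)cc(OC)c2)[C@H](c2ccc(OC)cc2)O4)[C@@H](c2ccc(OC)cc2)O3)cc1
A4 | alternative 3 | 6-O-ethyl hexa-O-methyl ether of the target | COc1ccc(/C=C/c2cc(OCC)cc3c2[C@H](c2cc(OC)c4c(c2)[C@@H](c2cc(OC)cc(OC)c2)[C@H](c2ccc(OC)cc2)O4)[C@@H](c2ccc(OC)cc2)O3)cc1
A5 | alternative 3 | ethoxyacetylene | C#COCC
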